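**Retrosynthetic overview**
- The outer dihydrofuran ring (O1'–C2'–C3'–C3a'–C7a') is cut last, by a biomimetic oxidative (3+2) cycloaddition: resorcinol ring C of dimer 17 plus the C7=C8 alkene of the resveratrol derivative 21 (C8–C3a' and C7–O1' bonds in one operation).
- Enabling feature: in ring C the C–H carbon flanked by the two C–OH carbons is a doubly ortho-activated C-nucleophile with an oxygen nucleophile next to it; in 21 the para-OH, conjugated through its ring to C7=C8, makes C8 electrophilic after two-electron oxidation and turns C7 into a quinone methide carbon.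
- Dimer 17: stilbene arm by Heck coupling; inner dihydrofuran ring by enantioselective rhodium-carbene C–H insertion (C2–C3 bond) of a diaryldiazomethane, then acid epimerisation to trans.
- Ring order: inner dihydrofuran ring (step 6), then outer dihydrofuran ring (step 14, last); all six benzene rings are bought.
- Final operation: global debenzylation with BCl3.

Key step: step 14

Assumption (chemistry): Rh2(S-PTAD)4 in step 6 is taken as the catalyst enantiomer that gives the drawn configuration; if it induces the opposite sense, its mirror-image catalyst is used. In step 14, the TRIP enantiomer that furnishes 24 as drawn is the one used.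

**Step 1**
Reactants: 1 4-bromo-2,6-difluorobenzaldehyde; 2 [4-(benzyloxy)phenyl]methanol
Product: 3 2,6-bis{[4-(benzyloxy)benzyl]oxy}-4-bromobenzaldehyde
Conditions: 2 (2.2 equiv in all), NaH (2.4 equiv), THF/DMF, 0 °C → 45 °C
Reagents that add atoms: [4-(benzyloxy)phenyl]methanol (second equivalent of 2), OCc1ccc(OCc2ccccc2)cc1
Why: Double nucleophilic aromatic substitution, in which two equivalents of the sodium alkoxide of 2 displace in turn the two fluorides ortho to the formyl group (the second needs gentle warming because the first alkoxy group deactivates the ring), while the bromide para to CHO is a far poorer leaving group and stays.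

**Step 2**
Reactants: 4 5-bromobenzene-1,3-diol
Product: 5 1-bromo-3,5-bis(triisopropylsilyloxy)benzene
Conditions: iPr3SiCl (2.3 equiv), imidazole, DMF, rt
Reagents that add atoms: chlorotriisopropylsilane, CC(C)[Si](Cl)(C(C)C)C(C)C
Why: Imidazole-promoted silylation of both phenols gives aryl silyl ethers that should tolerate Grignard formation, hydrazine, acid and palladium catalysis and are removable by fluoride alone.

**Step 3**
Reactants: 5 1-bromo-3,5-bis(triisopropylsilyloxy)benzene; 3 2,6-bis{[4-(benzyloxy)benzyl]oxy}-4-bromobenzaldehyde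
Product: 7 (2,6-bis{[4-(benzyloxy)benzyl]oxy}-4-bromophenyl)[3,5-bis(triisopropylsilyloxy)phenyl]methanol (racemic), via Grignard reagent 6 (not isolated)
Conditions: Mg, LiCl, THF, 40 °C; then 3, THF, 0 °C → rt; aq. NH4Cl
Reagents that add atoms: none
Why: Grignard formation and 1,2-addition to the aldehyde should proceed without touching the aryl bromide of 3 at 0 °C; the new carbinol centre is racemic and is destroyed in step 4.

**Step 4**
Reactants: 7 (2,6-bis{[4-(benzyloxy)benzyl]oxy}-4-bromophenyl)[3,5-bis(triisopropylsilyloxy)phenyl]methanol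
Product: 8 (2,6-bis{[4-(benzyloxy)benzyl]oxy}-4-bromophenyl)[3,5-bis(triisopropylsilyloxy)phenyl]methanone
Conditions: Dess–Martin periodinane, NaHCO3, CH2Cl2, rt
Reagents that add atoms: none
Why: Dess–Martin oxidation of a doubly benzylic secondary alcohol under buffered neutral conditions should leave silyl and benzyl ethers untouched.

**Step 5**
Reactants: 8 (2,6-bis{[4-(benzyloxy)benzyl]oxy}-4-bromophenyl)[3,5-bis(triisopropylsilyloxy)phenyl]methanone
Product: 9 [(2,6-bis{[4-(benzyloxy)benzyl]oxy}-4-bromophenyl)(3,5-bis(triisopropylsilyloxy)phenyl)methylidene]hydrazine (C=N isomer mixture)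
Conditions: N2H4·H2O (excess), AcOH (cat.), n-BuOH, 110 °C, sealed tube
Reagents that add atoms: hydrazine, NN
Why: Condensation of the diaryl ketone with hydrazine gives the N-unsubstituted hydrazone (either C=N isomer serves), and forcing conditions are chosen because two ortho-alkoxy groups shield the carbonyl.

**Step 6**
Reactants: 9 [(2,6-bis{[4-(benzyloxy)benzyl]oxy}-4-bromophenyl)(3,5-bis(triisopropylsilyloxy)phenyl)methylidene]hydrazine
Product: 11 (2R,3S)-2-[4-(benzyloxy)phenyl]-4-{[4-(benzyloxy)benzyl]oxy}-6-bromo-3-[3,5-bis(triisopropylsilyloxy)phenyl]-2,3-dihydrobenzofuran (cis), via diazo compound 10 (not isolated)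
Conditions: MnO2, CH2Cl2, 0 °C, filtration; then Rh2(S-PTAD)4 (1 mol%; PTAD = N-phthaloyl-adamantylglycinate), CH2Cl2/MeCN, −20 °C → rt
Reagents that add atoms: none
Why: Hydrazone oxidation gives the diaryldiazomethane, whose donor/donor rhodium carbene should undergo enantioselective intramolecular 1,5 C–H insertion into the benzylic ether C–H (the two ArCH2O groups are equivalent by rotation); the chiral dirhodium carboxylate fixes C3 as S and the insertion is expected to give the cis C2 epimer.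

**Step 7**
Reactants: 11 (2R,3S)-2-[4-(benzyloxy)phenyl]-4-{[4-(benzyloxy)benzyl]oxy}-6-bromo-3-[3,5-bis(triisopropylsilyloxy)phenyl]-2,3-dihydrobenzofuran
Product: 12 (2S,3S)-2-[4-(benzyloxy)phenyl]-6-bromo-3-[3,5-bis(triisopropylsilyloxy)phenyl]-2,3-dihydrobenzofuran-4-ol (trans)
Conditions: CF3CO2H (10 vol%), pentamethylbenzene, CH2Cl2, 0 °C
Reagents that add atoms: none
Why: Acid ionises the C2–O bond to a para-alkoxybenzylic cation that recloses to the thermodynamically favoured trans isomer without touching C3 (either ortho oxygen gives the same compound), and the same acid cleaves the 4-(benzyloxy)benzyl aryl ether (PMB-type acidolysis) with pentamethylbenzene as cation trap.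

**Step 8**
Reactants: 12 (2S,3S)-2-[4-(benzyloxy)phenyl]-6-bromo-3-[3,5-bis(triisopropylsilyloxy)phenyl]-2,3-dihydrobenzofuran-4-ol
Product: 13 (2S,3S)-4-(benzyloxy)-2-[4-(benzyloxy)phenyl]-6-bromo-3-[3,5-bis(triisopropylsilyloxy)phenyl]-2,3-dihydrobenzofuran
Conditions: BnBr, K2CO3, acetone, 50 °C
Reagents that add atoms: benzyl bromide, BrCc1ccccc1
Why: Williamson etherification caps the only free phenol so that the benzo ring of the inner dihydrobenzofuran cannot compete as a nucleophile in step 14; the mild carbonate in acetone should spare the aryl silyl ethers.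

**Step 9**
Reactants: 14 2,4-bis(benzyloxy)benzaldehyde
Product: 15 2,4-bis(benzyloxy)-1-vinylbenzene
Conditions: Ph3PCH3Br, KOtBu, THF, 0 °C → rt
Reagents that add atoms: methyltriphenylphosphonium bromide, C[P+](c1ccccc1)(c1ccccc1)c1ccccc1.[Br-]
Why: Wittig methylenation of an aromatic aldehyde with the non-stabilised ylide is reliable and has no stereochemical issue.

**Step 10**
Reactants: 13 (2S,3S)-4-(benzyloxy)-2-[4-(benzyloxy)phenyl]-6-bromo-3-[3,5-bis(triisopropylsilyloxy)phenyl]-2,3-dihydrobenzofuran; 15 2,4-bis(benzyloxy)-1-vinylbenzene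
Product: 16 (2S,3S)-4-(benzyloxy)-2-[4-(benzyloxy)phenyl]-6-{(E)-2-[2,4-bis(benzyloxy)phenyl]vinyl}-3-[3,5-bis(triisopropylsilyloxy)phenyl]-2,3-dihydrobenzofuran
Conditions: Pd(OAc)2 (5 mol%), P(o-tol)3 (10 mol%), Et3N, DMF, 100 °C
Reagents that add atoms: none
Why: Mizoroki–Heck coupling of the aryl bromide at the terminal carbon of the styrene should give the E-stilbene through syn-insertion and syn-β-hydride elimination, and the stereocentres are not involved.

**Step 11**
Reactants: 16 (2S,3S)-4-(benzyloxy)-2-[4-(benzyloxy)phenyl]-6-{(E)-2-[2,4-bis(benzyloxy)phenyl]vinyl}-3-[3,5-bis(triisopropylsilyloxy)phenyl]-2,3-dihydrobenzofuran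
Product: 17 5-[(2S,3S)-4-(benzyloxy)-2-[4-(benzyloxy)phenyl]-6-{(E)-2-[2,4-bis(benzyloxy)phenyl]vinyl}-2,3-dihydrobenzofuran-3-yl]benzene-1,3-diol
Conditions: Bu4NF, THF, 0 °C; aq. NH4Cl
Reagents that add atoms: none
Why: Fluoride cleaves only the two aryl silyl ethers, which frees the resorcinol ring C as the sole phenolic ring of the dimer.

**Step 12**
Reactants: 18 1,3-bis(benzyloxy)-5-bromobenzene; 19 4-vinylphenyl acetate
Product: 20 4-{(E)-2-[3,5-bis(benzyloxy)phenyl]vinyl}phenyl acetate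
Conditions: Pd(OAc)2 (5 mol%), P(o-tol)3 (10 mol%), Et3N, DMF, 100 °C
Reagents that add atoms: none
Why: Mizoroki–Heck coupling with 4-acetoxystyrene is an established way to E-configured protected resveratrol derivatives.

**Step 13**
Reactants: 20 4-{(E)-2-[3,5-bis(benzyloxy)phenyl]vinyl}phenyl acetate
Product: 21 4-{(E)-2-[3,5-bis(benzyloxy)phenyl]vinyl}phenol
Conditions: K2CO3 (cat.), MeOH/THF, rt
Reagents that add atoms: none
Why: Base-catalysed methanolysis of the aryl acetate frees the para-phenol and leaves the benzyl ethers and the alkene unchanged.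

**Step 14**
Reactants: 17 5-[(2S,3S)-4-(benzyloxy)-2-[4-(benzyloxy)phenyl]-6-{(E)-2-[2,4-bis(benzyloxy)phenyl]vinyl}-2,3-dihydrobenzofuran-3-yl]benzene-1,3-diol; 21 4-{(E)-2-[3,5-bis(benzyloxy)phenyl]vinyl}phenol
Product: 24 (2S,3S)-3-[3,5-bis(benzyloxy)phenyl]-6-[(2S,3S)-4-(benzyloxy)-2-[4-(benzyloxy)phenyl]-6-{(E)-2-[2,4-bis(benzyloxy)phenyl]vinyl}-2,3-dihydrobenzofuran-3-yl]-2-(4-hydroxyphenyl)-2,3-dihydrobenzofuran-4-ol, via quinone methide cation 22 (not isolated), via para-quinone methide 23 (not isolated)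
Conditions: DDQ (1.1 equiv), enantiopure TRIP (10 mol%; TRIP = 3,3'-bis(2,4,6-triisopropylphenyl)-1,1'-binaphthyl-2,2'-diyl hydrogen phosphate), 4 Å MS, CH2Cl2/toluene, −40 °C, slow addition of 21 (1.2 equiv)
Reagents that add atoms: none
Why: Proposed new method: DDQ removes two electrons and a proton from the 4-hydroxystilbene 21, the most easily oxidised phenol present, to give cation 22 as an ion pair with the chiral phosphate, in which C8 (the carbon carrying the 3,5-dibenzyloxyphenyl ring) is the electrophilic end; the ring C carbon of 17 lying between the two C–OH carbons attacks C8 (Friedel–Crafts step, C–C bond) to give para-quinone methide 23, and one of the two flanking OH groups (equivalent by rotation) then adds to the quinone methide carbon C7 (C–O bond). The closest known reactions are the biomimetic one-electron oxidative couplings of 4-hydroxystilbenes to viniferin-type trans-2,3-diaryl-2,3-dihydrobenzofurans, oxidative couplings run with DDQ and a chiral phosphoric acid through chiral ion pairs, and phosphoric-acid-catalysed additions of phenols to para-quinone methides; new here are the cross-coupling with a separate resorcinol and the control of the C8 face by the phosphate. The furan ring closes by a 5-exo-trig oxa-conjugate (1,6) addition. C3' is set in the C–C bond-forming step by the chiral phosphate, which is hydrogen-bonded to a ring C hydroxyl and ion-paired with 22 and so should expose one face of C8 (the stereocentres of 17 are too remote to influence it); C2' is set in the ring closure, which places the two aryl groups trans and is reversible through 23, so that trans is also the thermodynamic outcome. The step needs chemoselective oxidation (17 offers only a harder-to-oxidise resorcinol and ethers), cross-coupling over self-coupling (21 is added slowly and its own resorcinol ring is benzylated, so it has no competing C,O-dinucleophile), and attack at the ring C carbon between the hydroxyls (it is ortho to both OH groups, and the two other ring C positions are shielded by the adjacent C3 substituent of the inner dihydrobenzofuran).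

**Step 15**
Reactants: 24 (2S,3S)-3-[3,5-bis(benzyloxy)phenyl]-6-[(2S,3S)-4-(benzyloxy)-2-[4-(benzyloxy)phenyl]-6-{(E)-2-[2,4-bis(benzyloxy)phenyl]vinyl}-2,3-dihydrobenzofuran-3-yl]-2-(4-hydroxyphenyl)-2,3-dihydrobenzofuran-4-ol
Product: 25 4-[(E)-2-{(2S,3S)-3-[(2S,3S)-3-(3,5-dihydroxyphenyl)-4-hydroxy-2-(4-hydroxyphenyl)-2,3-dihydrobenzofuran-6-yl]-4-hydroxy-2-(4-hydroxyphenyl)-2,3-dihydrobenzofuran-6-yl}vinyl]benzene-1,3-diol (CNP0186204.1)
Conditions: BCl3, pentamethylbenzene, CH2Cl2, −78 °C; then MeOH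
Reagents that add atoms: none
Why: Lewis-acid debenzylation with a non-basic cation scavenger at low temperature should remove all six benzyl ethers without hydrogenation, so the stilbene and both benzylic C–O bonds survive, and any transient opening at C2 or C2' recloses to the trans isomers.

**Compound list**
1 | 4-bromo-2,6-difluorobenzaldehyde | O=Cc1c(F)cc(Br)cc1F | starting material
2 | [4-(benzyloxy)phenyl]methanol | OCc1ccc(OCc2ccccc2)cc1 | starting material
3 | 2,6-bis{[4-(benzyloxy)benzyl]oxy}-4-bromobenzaldehyde | O=Cc1c(OCc2ccc(OCc3ccccc3)cc2)cc(Br)cc1OCc1ccc(OCc2ccccc2)cc1 | intermediate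
4 | 5-bromobenzene-1,3-diol | Oc1cc(O)cc(Br)c1 | starting material
5 | 1-bromo-3,5-bis(triisopropylsilyloxy)benzene | CC(C)[Si](Oc1cc(Br)cc(O[Si](C(C)C)(C(C)C)C(C)C)c1)(C(C)C)C(C)C | intermediate
6 | [3,5-bis(triisopropylsilyloxy)phenyl]magnesium bromide | CC(C)[Si](Oc1cc([Mg]Br)cc(O[Si](C(C)C)(C(C)C)C(C)C)c1)(C(C)C)C(C)C | intermediate
7 | (2,6-bis{[4-(benzyloxy)benzyl]oxy}-4-bromophenyl)[3,5-bis(triisopropylsilyloxy)phenyl]methanol (racemic) | OC(c1cc(O[Si](C(C)C)(C(C)C)C(C)C)cc(O[Si](C(C)C)(C(C)C)C(C)C)c1)c1c(OCc2ccc(OCc3ccccc3)cc2)cc(Br)cc1OCc1ccc(OCc2ccccc2)cc1 | intermediate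
8 | (2,6-bis{[4-(benzyloxy)benzyl]oxy}-4-bromophenyl)[3,5-bis(triisopropylsilyloxy)phenyl]methanone | O=C(c1cc(O[Si](C(C)C)(C(C)C)C(C)C)cc(O[Si](C(C)C)(C(C)C)C(C)C)c1)c1c(OCc2ccc(OCc3ccccc3)cc2)cc(Br)cc1OCc1ccc(OCc2ccccc2)cc1 | intermediate
9 | hydrazone of ketone 8 (C=N isomer mixture) | NN=C(c1cc(O[Si](C(C)C)(C(C)C)C(C)C)cc(O[Si](C(C)C)(C(C)C)C(C)C)c1)c1c(OCc2ccc(OCc3ccccc3)cc2)cc(Br)cc1OCc1ccc(OCc2ccccc2)cc1 | intermediate
10 | 1,3-bis{[4-(benzyloxy)benzyl]oxy}-5-bromo-2-{diazo[3,5-bis(triisopropylsilyloxy)phenyl]methyl}benzene | [N-]=[N+]=C(c1cc(O[Si](C(C)C)(C(C)C)C(C)C)cc(O[Si](C(C)C)(C(C)C)C(C)C)c1)c1c(OCc2ccc(OCc3ccccc3)cc2)cc(Br)cc1OCc1ccc(OCc2ccccc2)cc1 | intermediate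
11 | (2R,3S)-2-[4-(benzyloxy)phenyl]-4-{[4-(benzyloxy)benzyl]oxy}-6-bromo-3-[3,5-bis(triisopropylsilyloxy)phenyl]-2,3-dihydrobenzofuran (cis) | c1ccccc1COc1ccc([C@@H]2Oc3cc(Br)cc(OCc4ccc(OCc5ccccc5)cc4)c3[C@@H]2c2cc(O[Si](C(C)C)(C(C)C)C(C)C)cc(O[Si](C(C)C)(C(C)C)C(C)C)c2)cc1 | intermediate
12 | (2S,3S)-2-[4-(benzyloxy)phenyl]-6-bromo-3-[3,5-bis(triisopropylsilyloxy)phenyl]-2,3-dihydrobenzofuran-4-ol (trans) | c1ccccc1COc1ccc([C@H]2Oc3cc(Br)cc(O)c3[C@@H]2c2cc(O[Si](C(C)C)(C(C)C)C(C)C)cc(O[Si](C(C)C)(C(C)C)C(C)C)c2)cc1 | intermediate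
13 | (2S,3S)-4-(benzyloxy)-2-[4-(benzyloxy)phenyl]-6-bromo-3-[3,5-bis(triisopropylsilyloxy)phenyl]-2,3-dihydrobenzofuran | c1ccccc1COc1ccc([C@H]2Oc3cc(Br)cc(OCc4ccccc4)c3[C@@H]2c2cc(O[Si](C(C)C)(C(C)C)C(C)C)cc(O[Si](C(C)C)(C(C)C)C(C)C)c2)cc1 | intermediate
14 | 2,4-bis(benzyloxy)benzaldehyde | O=Cc1ccc(OCc2ccccc2)cc1OCc1ccccc1 | starting material
15 | 2,4-bis(benzyloxy)-1-vinylbenzene | C=Cc1ccc(OCc2ccccc2)cc1OCc1ccccc1 | intermediate
16 | (2S,3S)-4-(benzyloxy)-2-[4-(benzyloxy)phenyl]-6-{(E)-2-[2,4-bis(benzyloxy)phenyl]vinyl}-3-[3,5-bis(triisopropylsilyloxy)phenyl]-2,3-dihydrobenzofuran | c1ccccc1COc1ccc([C@H]2Oc3cc(/C=C/c4ccc(OCc5ccccc5)cc4OCc4ccccc4)cc(OCc4ccccc4)c3[C@@H]2c2cc(O[Si](C(C)C)(C(C)C)C(C)C)cc(O[Si](C(C)C)(C(C)C)C(C)C)c2)cc1 | intermediate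
17 | 5-[(2S,3S)-4-(benzyloxy)-2-[4-(benzyloxy)phenyl]-6-{(E)-2-[2,4-bis(benzyloxy)phenyl]vinyl}-2,3-dihydrobenzofuran-3-yl]benzene-1,3-diol | c1ccccc1COc1ccc([C@H]2Oc3cc(/C=C/c4ccc(OCc5ccccc5)cc4OCc4ccccc4)cc(OCc4ccccc4)c3[C@@H]2c2cc(O)cc(O)c2)cc1 | intermediate
18 | 1,3-bis(benzyloxy)-5-bromobenzene | Brc1cc(OCc2ccccc2)cc(OCc2ccccc2)c1 | starting material
19 | 4-vinylphenyl acetate | CC(=O)Oc1ccc(C=C)cc1 | starting material
20 | 4-{(E)-2-[3,5-bis(benzyloxy)phenyl]vinyl}phenyl acetate | CC(=O)Oc1ccc(/C=C/c2cc(OCc3ccccc3)cc(OCc3ccccc3)c2)cc1 | intermediate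
21 | 4-{(E)-2-[3,5-bis(benzyloxy)phenyl]vinyl}phenol | Oc1ccc(/C=C/c2cc(OCc3ccccc3)cc(OCc3ccccc3)c2)cc1 | intermediate
22 | quinone methide cation from 21 (cation drawn; counter-ion is the phosphate of the catalyst) | O=C1C=CC(=C[CH+]c2cc(OCc3ccccc3)cc(OCc3ccccc3)c2)C=C1 | intermediate
23 | para-quinone methide: 4-{(S)-2-[3,5-bis(benzyloxy)phenyl]-2-[2,6-dihydroxy-4-(inner (2S,3S)-dihydrobenzofuran-3-yl)phenyl]ethylidene}cyclohexa-2,5-dienone | O=C1C=CC(=C[C@H](c2c(O)cc(cc2O)[C@H]2c3c(OCc4ccccc4)cc(/C=C/c4ccc(OCc5ccccc5)cc4OCc4ccccc4)cc3O[C@@H]2c2ccc(OCc3ccccc3)cc2)c2cc(OCc3ccccc3)cc(OCc3ccccc3)c2)C=C1 | intermediate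
24 | (2S,3S)-3-[3,5-bis(benzyloxy)phenyl]-6-[(2S,3S)-4-(benzyloxy)-2-[4-(benzyloxy)phenyl]-6-{(E)-2-[2,4-bis(benzyloxy)phenyl]vinyl}-2,3-dihydrobenzofuran-3-yl]-2-(4-hydroxyphenyl)-2,3-dihydrobenzofuran-4-ol | c1ccccc1COc1ccc([C@H]2Oc3cc(/C=C/c4ccc(OCc5ccccc5)cc4OCc4ccccc4)cc(OCc4ccccc4)c3[C@@H]2c2cc(O)c3c(c2)O[C@H](c2ccc(O)cc2)[C@H]3c2cc(OCc3ccccc3)cc(OCc3ccccc3)c2)cc1 | intermediate
25 | 4-[(E)-2-{(2S,3S)-3-[(2S,3S)-3-(3,5-dihydroxyphenyl)-4-hydroxy-2-(4-hydroxyphenyl)-2,3-dihydrobenzofuran-6-yl]-4-hydroxy-2-(4-hydroxyphenyl)-2,3-dihydrobenzofuran-6-yl}vinyl]benzene-1,3-diol (CNP0186204.1) | Oc1ccc([C@H]2Oc3cc(/C=C/c4ccc(O)cc4O)cc(O)c3[C@@H]2c2cc(O)c3c(c2)O[C@H](c2ccc(O)cc2)[C@H]3c2cc(O)cc(O)c2)cc1 | target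

**Step count and risks**
Total steps: 15. Longest linear sequence: 11 steps (steps 1, 3, 4, 5, 6, 7, 8, 10, 11, 14, 15, from compound 1).

Most likely to fail, step 14 (Proposed new method): self-coupling of oxidised 21 may outrun the cross-coupling, the chiral anion may discriminate the two faces of C8 poorly (giving the (2'R,3'R) diastereomer as well), or ring C may be attacked at a carbon next to C3. Fallback by known reaction types, setting out from 17 and 21 and coming back at 24: phenol 21 is converted with Tf2O and pyridine into the aryl triflate F1. Shi epoxidation of F1 (L-sorbose-derived enantiomer of the fructose ketone catalyst, KHSO5 as Oxone, K2CO3, MeCN/dimethoxymethane, 0 °C) gives the (2S,3S)-trans-epoxide F2. Resorcinol 17 opens F2 in (CF3)2CHOH in a Friedel–Crafts reaction with inversion at the carbon carrying the 3,5-dibenzyloxyphenyl ring, because the electron-poor 4-triflyloxyphenyl ring disfavours cation character at the other carbon; this gives alcohol F3. Mitsunobu etherification (PPh3, diisopropyl azodicarboxylate, THF) closes the furan ring with inversion at the carbinol carbon to the trans-dihydrobenzofuran triflate F4. Et4NOH in dioxane/water cleaves the triflate to 24. Both new stereocentres then come from the epoxide by two inversions.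

Second, step 6: enantio-induction may be low, or the carbene may dimerise to the azine, because the carbene carbon is flanked by two ortho-alkoxy groups. Fallback by resolution, setting out from 9 and coming back at 12: hydrazone 9 is oxidised as before and the diazo compound 10 is cyclised with achiral Rh2(OAc)4 to the racemic cis compound F5. The acid treatment of step 7 gives the racemic trans phenol F6. Esterification with N-Boc-L-proline (EDC·HCl, DMAP, CH2Cl2) gives the diastereomeric esters F7 ((2S,3S)) and F8 ((2R,3R)), which are separated by chromatography or crystallisation. Pyrrolidine in THF cleaves F7 to 12.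

Third, step 5: condensation at the doubly ortho-shielded carbonyl may be slow or incomplete, and the silyl ethers may be lost under the forcing conditions. Fallback through a more reactive C=S group, setting out from 8 and coming back at 9: ketone 8 is thionated with Lawesson's reagent (toluene, 110 °C) to thioketone F9, which should react with hydrazine hydrate at room temperature with loss of H2S to give 9.

**Further compounds**
F1 | step 14 | 4-{(E)-2-[3,5-bis(benzyloxy)phenyl]vinyl}phenyl trifluoromethanesulfonate | O=S(=O)(Oc1ccc(/C=C/c2cc(OCc3ccccc3)cc(OCc3ccccc3)c2)cc1)C(F)(F)F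
F2 | step 14 | (2S,3S)-2-[3,5-bis(benzyloxy)phenyl]-3-[4-(trifluoromethylsulfonyloxy)phenyl]oxirane | O1[C@@H](c2ccc(OS(=O)(=O)C(F)(F)F)cc2)[C@@H]1c1cc(OCc2ccccc2)cc(OCc2ccccc2)c1
F3 | step 14 | (1R,2S)-2-[3,5-bis(benzyloxy)phenyl]-2-{4-[(2S,3S)-4-(benzyloxy)-2-[4-(benzyloxy)phenyl]-6-{(E)-2-[2,4-bis(benzyloxy)phenyl]vinyl}-2,3-dihydrobenzofuran-3-yl]-2,6-dihydroxyphenyl}-1-[4-(trifluoromethylsulfonyloxy)phenyl]ethanol | O[C@@H](c1ccc(OS(=O)(=O)C(F)(F)F)cc1)[C@H](c1c(O)cc(cc1O)[C@H]1c2c(OCc3ccccc3)cc(/C=C/c3ccc(OCc4ccccc4)cc3OCc3ccccc3)cc2O[C@@H]1c1ccc(OCc2ccccc2)cc1)c1cc(OCc2ccccc2)cc(OCc2ccccc2)c1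
F4 | step 14 | 4-{(2S,3S)-3-[3,5-bis(benzyloxy)phenyl]-6-[(2S,3S)-4-(benzyloxy)-2-[4-(benzyloxy)phenyl]-6-{(E)-2-[2,4-bis(benzyloxy)phenyl]vinyl}-2,3-dihydrobenzofuran-3-yl]-4-hydroxy-2,3-dihydrobenzofuran-2-yl}phenyl trifluoromethanesulfonate | c1ccccc1COc1ccc([C@H]2Oc3cc(/C=C/c4ccc(OCc5ccccc5)cc4OCc4ccccc4)cc(OCc4ccccc4)c3[C@@H]2c2cc(O)c3c(c2)O[C@H](c2ccc(OS(=O)(=O)C(F)(F)F)cc2)[C@H]3c2cc(OCc3ccccc3)cc(OCc3ccccc3)c2)cc1
F5 | step 6 | racemic cis-2-[4-(benzyloxy)phenyl]-4-{[4-(benzyloxy)benzyl]oxy}-6-bromo-3-[3,5-bis(triisopropylsilyloxy)phenyl]-2,3-dihydrobenzofuran (racemate; the (2R,3S) enantiomer is drawn) | c1ccccc1COc1ccc([C@@H]2Oc3cc(Br)cc(OCc4ccc(OCc5ccccc5)cc4)c3[C@@H]2c2cc(O[Si](C(C)C)(C(C)C)C(C)C)cc(O[Si](C(C)C)(C(C)C)C(C)C)c2)cc1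
F6 | step 6 | racemic trans-2-[4-(benzyloxy)phenyl]-6-bromo-3-[3,5-bis(triisopropylsilyloxy)phenyl]-2,3-dihydrobenzofuran-4-ol (racemate; the (2S,3S) enantiomer is drawn) | c1ccccc1COc1ccc([C@H]2Oc3cc(Br)cc(O)c3[C@@H]2c2cc(O[Si](C(C)C)(C(C)C)C(C)C)cc(O[Si](C(C)C)(C(C)C)C(C)C)c2)cc1
F7 | step 6 | (2S,3S)-2-[4-(benzyloxy)phenyl]-6-bromo-3-[3,5-bis(triisopropylsilyloxy)phenyl]-2,3-dihydrobenzofuran-4-yl N-Boc-L-prolinate | c1ccccc1COc1ccc([C@H]2Oc3cc(Br)cc(OC(=O)[C@@H]4CCCN4C(=O)OC(C)(C)C)c3[C@@H]2c2cc(O[Si](C(C)C)(C(C)C)C(C)C)cc(O[Si](C(C)C)(C(C)C)C(C)C)c2)cc1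
F8 | step 6 | (2R,3R)-2-[4-(benzyloxy)phenyl]-6-bromo-3-[3,5-bis(triisopropylsilyloxy)phenyl]-2,3-dihydrobenzofuran-4-yl N-Boc-L-prolinate | c1ccccc1COc1ccc([C@@H]2Oc3cc(Br)cc(OC(=O)[C@@H]4CCCN4C(=O)OC(C)(C)C)c3[C@H]2c2cc(O[Si](C(C)C)(C(C)C)C(C)C)cc(O[Si](C(C)C)(C(C)C)C(C)C)c2)cc1
F9 | step 5 | (2,6-bis{[4-(benzyloxy)benzyl]oxy}-4-bromophenyl)[3,5-bis(triisopropylsilyloxy)phenyl]methanethione | S=C(c1cc(O[Si](C(C)C)(C(C)C)C(C)C)cc(O[Si](C(C)C)(C(C)C)C(C)C)c1)c1c(OCc2ccc(OCc3ccccc3)cc2)cc(Br)cc1OCc1ccc(OCc2ccccc2)cc1
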